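**Retrosynthetic overview**
- The target is reached by hydrogenolysis of 14 benzyl ethers and the C8–Br bond of a perbenzylated bis-galloyl ester, which comes from the bis-TBS 4→6 dimer by desilylation and acylation of both 3-hydroxyls.
- The strategy rests on upper C4, a diarylmethine between upper A-ring carbon C4a and lower A-ring carbon C6. Because the lower A ring carries oxygen at C5, C7 and C8a, a C4 cation is a quinone-methide-like 2,4,6-trioxygenated benzyl cation. Disconnecting C4–C4a gives an open-chain carbinol whose 3,5-bis(benzyloxy)phenyl ether on C2 closes the upper pyran by Friedel–Crafts alkylation.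
- The carbinol comes from C4–C6 bond formation: the 6-magnesiated 8-bromo lower flavan (from the 8-bromo-6-iodo compound; Br blocks C8, I marks C6) adds to an α-silyloxy-β-aryloxy aldehyde.
- The aldehyde comes from a Z-cinnamate by Jacobsen cis-epoxidation and benzylic phenoxide opening with inversion, which set upper C3 and C2.
- Ring order: the lower chroman and all aryl rings are bought in; the upper pyran is the only ring made and is closed in the key step.

Key step: step 11

Assumption: 3,4,5-tris(benzyloxy)benzoic acid is bought as such, and the carbinol from the fragment union is carried on as the mixture of its two carbinol epimers, since both ionise to the same cation.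

**Upper C2–C3–C4 chain**

Step 1
Reactants: 1 3,4-bis(benzyloxy)benzaldehyde
Product: 2 methyl (2Z)-3-[3,4-bis(benzyloxy)phenyl]prop-2-enoate
Conditions: (CF3CH2O)2P(O)CH2CO2Me, KHMDS, 18-crown-6, THF, −78 °C
Reagents that add atoms: methyl 2-[bis(2,2,2-trifluoroethoxy)phosphoryl]acetate, COC(=O)CP(=O)(OCC(F)(F)F)OCC(F)(F)F
Why: Still–Gennari olefination; the electron-poor phosphonate under dissociating conditions eliminates quickly from the kinetic adduct and should give the Z-enoate from an aromatic aldehyde.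

Step 2
Reactants: 2 methyl (2Z)-3-[3,4-bis(benzyloxy)phenyl]prop-2-enoate
Product: 3 methyl (2S,3S)-3-[3,4-bis(benzyloxy)phenyl]oxirane-2-carboxylate (cis-glycidate)
Conditions: (S,S)-Jacobsen (salen)Mn(III)Cl (6 mol %), 4-phenylpyridine N-oxide (0.25 equiv), buffered aq NaOCl (pH 11.3), CH2Cl2, 0–4 °C
Reagents that add atoms: sodium hypochlorite, [Na+].[O-]Cl
Why: Jacobsen–Katsuki epoxidation of a cis-cinnamate ester; the (S,S)-catalyst should set both epoxide carbons as S (the (R,R)-catalyst gives the (2R,3R)-cis-phenylglycidate in the parent series), and the minor trans-epoxide from stepwise collapse is removed by chromatography.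

Step 3
Reactants: 3 methyl (2S,3S)-3-[3,4-bis(benzyloxy)phenyl]oxirane-2-carboxylate; 4 3,5-bis(benzyloxy)phenol
Product: 5 methyl (2S,3R)-3-[3,4-bis(benzyloxy)phenyl]-3-[3,5-bis(benzyloxy)phenoxy]-2-hydroxypropanoate
Conditions: 4 (1.3 equiv), Cs2CO3 (0.3 equiv), DMF, 50 °C
Reagents that add atoms: none
Why: Base-catalysed SN2 opening of a 3-arylglycidate by a phenoxide at the benzylic carbon with inversion sets the aryl ether carbon (future upper C2) as R and leaves the C2–O bond (future upper C3) untouched; caesium phenoxide in DMF favours O- over C-alkylation, and cis-epoxide plus anti opening gives the 2,3-cis flavan relationship.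

Step 4
Reactants: 5 methyl (2S,3R)-3-[3,4-bis(benzyloxy)phenyl]-3-[3,5-bis(benzyloxy)phenoxy]-2-hydroxypropanoate
Product: 6 methyl (2S,3R)-3-[3,4-bis(benzyloxy)phenyl]-3-[3,5-bis(benzyloxy)phenoxy]-2-[(tert-butyldimethylsilyl)oxy]propanoate
Conditions: TBSOTf, 2,6-lutidine, CH2Cl2, 0 °C
Reagents that add atoms: tert-butyldimethylsilyl triflate, CC(C)(C)[Si](C)(C)OS(=O)(=O)C(F)(F)F
Why: Silylation of a hindered secondary α-hydroxy ester with the silyl triflate and a non-nucleophilic base; no stereocentre is touched.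

Step 5
Reactants: 6 methyl (2S,3R)-3-[3,4-bis(benzyloxy)phenyl]-3-[3,5-bis(benzyloxy)phenoxy]-2-[(tert-butyldimethylsilyl)oxy]propanoate
Product: 7 (2S,3R)-3-[3,4-bis(benzyloxy)phenyl]-3-[3,5-bis(benzyloxy)phenoxy]-2-[(tert-butyldimethylsilyl)oxy]propanal
Conditions: DIBAL-H (1.1 equiv), CH2Cl2, −78 °C; Rochelle salt; used crude
Reagents that add atoms: none
Why: Partial DIBAL reduction of an α-silyloxy ester stops at the aluminium hemiacetal at −78 °C; the aldehyde is used at once to avoid epimerisation at the α-carbon.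

**Lower flavan**

Step 6
Reactants: 8 (−)-epicatechin, (2R,3R)
Product: 9 5,7,3',4'-tetra-O-benzyl-(−)-epicatechin, (2R,3R)-5,7-bis(benzyloxy)-2-[3,4-bis(benzyloxy)phenyl]chroman-3-ol
Conditions: BnBr (4.4 equiv), K2CO3, DMF, 0 °C → rt, Ar
Reagents that add atoms: benzyl bromide, BrCc1ccccc1
Why: Williamson etherification; carbonate deprotonates only the four phenols, and low temperature under argon limits C2 epimerisation and oxidation.

Step 7
Reactants: 9 5,7,3',4'-tetra-O-benzyl-(−)-epicatechin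
Product: 10 5,7,3',4'-tetra-O-benzyl-3-O-(tert-butyldimethylsilyl)-(−)-epicatechin, (2R,3R)
Conditions: TBSCl, imidazole, DMF, rt
Reagents that add atoms: tert-butyldimethylsilyl chloride, CC(C)(C)[Si](C)(C)Cl
Why: Imidazole-promoted silylation of the single secondary alcohol.

Step 8
Reactants: 10 5,7,3',4'-tetra-O-benzyl-3-O-(tert-butyldimethylsilyl)-(−)-epicatechin
Product: 11 8-bromo-5,7,3',4'-tetra-O-benzyl-3-O-(tert-butyldimethylsilyl)-(−)-epicatechin, (2R,3R)
Conditions: NBS (1.0 equiv), CH2Cl2, −78 → 0 °C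
Reagents that add atoms: N-bromosuccinimide, O=C1CCC(=O)N1Br
Why: Electrophilic aromatic bromination; C8 is the most nucleophilic position of the 5,7-dibenzyloxy A ring, and one equivalent at low temperature should stop at the monobromide.

Step 9
Reactants: 11 8-bromo-5,7,3',4'-tetra-O-benzyl-3-O-(tert-butyldimethylsilyl)-(−)-epicatechin
Product: 12 8-bromo-6-iodo-5,7,3',4'-tetra-O-benzyl-3-O-(tert-butyldimethylsilyl)-(−)-epicatechin, (2R,3R)
Conditions: NIS (1.2 equiv), TFA (10 mol %), CH2Cl2/MeCN, 0 °C → rt, dark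
Reagents that add atoms: N-iodosuccinimide, O=C1CCC(=O)N1I
Why: Acid-catalysed electrophilic iodination at C6, the only free position left on the trioxygenated A ring; the catechol diether ring is much less activated.

**Union, key step and end game**

Step 10
Reactants: 12 8-bromo-6-iodo-5,7,3',4'-tetra-O-benzyl-3-O-(tert-butyldimethylsilyl)-(−)-epicatechin; 7 (2S,3R)-3-[3,4-bis(benzyloxy)phenyl]-3-[3,5-bis(benzyloxy)phenoxy]-2-[(tert-butyldimethylsilyl)oxy]propanal
Product: 14 (1RS,2R,3R)-3-[3,4-bis(benzyloxy)phenyl]-3-[3,5-bis(benzyloxy)phenoxy]-2-[(tert-butyldimethylsilyl)oxy]-1-[(2R,3R)-5,7-bis(benzyloxy)-2-[3,4-bis(benzyloxy)phenyl]-8-bromo-3-[(tert-butyldimethylsilyl)oxy]chroman-6-yl]propan-1-ol (carbinol epimers), via arylmagnesium chloride 13 (not isolated)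
Conditions: i-PrMgCl·LiCl (1.1 equiv), THF, −20 °C; then 7, −40 → 0 °C; pH 7 buffer
Reagents that add atoms: isopropylmagnesium chloride, CC(C)[Mg]Cl
Why: Iodine–magnesium exchange with the turbo-Grignard reagent is much faster for the aryl iodide than for the aryl bromide and gives the C6 arylmagnesium chloride, whose MgCl comes from the reagent and is lost again on work-up; the arylmagnesium adds 1,2 to the aldehyde (Grignard addition), and the new carbinol centre needs no control because it is ionised in the next step.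

Step 11
Reactants: 14 open-chain aryl ether carbinol (carbinol epimers)
Product: 16 bis-3-O-TBS perbenzylated 8-bromo epicatechin-(4β→6)-epicatechin, via benzylic cation 15 (not isolated)
Conditions: BF3·OEt2 (0.3 equiv), 4 Å MS, CH2Cl2 (5 mM), −78 → −30 °C; Et3N quench
Reagents that add atoms: none
Why: The Lewis acid ionises the C4 carbinol of both epimers to the benzylic cation, which is delocalised onto the C5, C7 and C8a oxygens of the lower A ring, and the tethered 3,5-bis(benzyloxy)phenyl ether attacks it through either of its equivalent ortho carbons before rearomatising. The closest known reaction type is the acid-mediated intramolecular Friedel–Crafts cyclisation of 1-aryl-3-aryloxypropan-1-ols to 4-arylchromans, together with the 3,4-trans capture of flavan C4 cations in procyanidin couplings. The upper pyran closes in a six-membered mode, exo with respect to the quinone-methide-like C4–C6 bond, through a chair-like transition state with the C2 aryl equatorial. The new stereocentre C4 is controlled by C3: the cis 3-silyloxy group is then axial and the lower aryl takes the pseudo-axial site anti to it, clear of the peri 5-benzyloxy group and with C3–H rather than C3–O aligned with the cationic p-orbital, and reversibility under acid favours the same 3,4-trans isomer, so the product keeps the upper unit 2R,3R and 2,3-cis with the lower flavan on C4 trans to the 3-silyloxy group. The step needs ionisation at C4 rather than at the C2 aryl ether (secured by the trioxygenated lower ring), chroman closure rather than indane closure onto the catechol ring (secured by the more nucleophilic phloroglucinol-type ring and the six-membered transition state), and intramolecular rather than intermolecular alkylation (secured by high dilution and by the C8 bromine, which leaves the lower A ring without a free nucleophilic carbon).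

Step 12
Reactants: 16 bis-TBS perbenzylated 8-bromo 4β→6 dimer
Product: 17 5,7,3',4'-tetra-O-benzyl-(−)-epicatechin-(4β→6)-[8-bromo-5,7,3',4'-tetra-O-benzyl-(−)-epicatechin] (both 3-hydroxyls free)
Conditions: TBAF (4 equiv), AcOH (4 equiv), THF, rt → 45 °C
Reagents that add atoms: none
Why: Fluoride-mediated cleavage of both secondary silyl ethers; acetic acid buffering keeps the medium near neutral, and benzyl ethers, aryl bromide and the interflavan bond should be inert.

Step 13
Reactants: 18 3,4,5-tris(benzyloxy)benzoic acid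
Product: 19 3,4,5-tris(benzyloxy)benzoyl chloride
Conditions: (COCl)2, DMF (cat.), CH2Cl2, 0 °C → rt; evaporate, use crude
Reagents that add atoms: oxalyl chloride, O=C(Cl)C(Cl)=O
Why: Acid chloride formation through the Vilsmeier-type chloroiminium catalyst.

Step 14
Reactants: 17 diol; 19 3,4,5-tris(benzyloxy)benzoyl chloride
Product: 20 3,3'-bis-O-[3,4,5-tris(benzyloxy)benzoyl] derivative of 17 (perbenzylated 8-bromo procyanidin B-5 digallate)
Conditions: 19 (4 equiv), DMAP, pyridine, CH2Cl2, rt → 40 °C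
Reagents that add atoms: none
Why: DMAP-catalysed acylation by an acid chloride; the acylpyridinium is reactive enough to esterify the hindered axial 3-hydroxyl of the upper unit as well as the lower one.

Step 15
Reactants: 20 perbenzylated 8-bromo digallate
Product: 21 procyanidin B-5 3,3'-di-O-gallate
Conditions: H2 (1 atm), 20% Pd(OH)2/C, Et3N (1.2 equiv), THF/MeOH/H2O, rt
Reagents that add atoms: none
Why: Catalytic hydrogenolysis over Pearlman's catalyst should cleave all 14 benzyl ethers and hydrodebrominate C8, with triethylamine trapping the HBr; esters and stereocentres are not affected.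

**Compound list**
1 | 3,4-bis(benzyloxy)benzaldehyde | O=Cc1ccc(OCc5ccccc5)c(OCc5ccccc5)c1 | starting material
2 | methyl (2Z)-3-[3,4-bis(benzyloxy)phenyl]prop-2-enoate | COC(=O)/C=C\c1ccc(OCc5ccccc5)c(OCc5ccccc5)c1 | intermediate
3 | methyl (2S,3S)-3-[3,4-bis(benzyloxy)phenyl]oxirane-2-carboxylate | COC(=O)[C@H]1O[C@H]1c1ccc(OCc5ccccc5)c(OCc5ccccc5)c1 | intermediate
4 | 3,5-bis(benzyloxy)phenol | Oc1cc(OCc5ccccc5)cc(OCc5ccccc5)c1 | starting material
5 | methyl (2S,3R)-3-[3,4-bis(benzyloxy)phenyl]-3-[3,5-bis(benzyloxy)phenoxy]-2-hydroxypropanoate | O[C@@H]([C@H](Oc1cc(OCc5ccccc5)cc(OCc5ccccc5)c1)c1ccc(OCc5ccccc5)c(OCc5ccccc5)c1)C(=O)OC | intermediate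
6 | methyl (2S,3R)-3-[3,4-bis(benzyloxy)phenyl]-3-[3,5-bis(benzyloxy)phenoxy]-2-[(tert-butyldimethylsilyl)oxy]propanoate | CC(C)(C)[Si](C)(C)O[C@@H]([C@H](Oc1cc(OCc5ccccc5)cc(OCc5ccccc5)c1)c1ccc(OCc5ccccc5)c(OCc5ccccc5)c1)C(=O)OC | intermediate
7 | (2S,3R)-3-[3,4-bis(benzyloxy)phenyl]-3-[3,5-bis(benzyloxy)phenoxy]-2-[(tert-butyldimethylsilyl)oxy]propanal | CC(C)(C)[Si](C)(C)O[C@@H]([C@H](Oc1cc(OCc5ccccc5)cc(OCc5ccccc5)c1)c1ccc(OCc5ccccc5)c(OCc5ccccc5)c1)C=O | intermediate
8 | (−)-epicatechin | O[C@@H]1Cc2c(O)cc(O)cc2O[C@@H]1c1ccc(O)c(O)c1 | starting material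
9 | 5,7,3',4'-tetra-O-benzyl-(−)-epicatechin | O[C@@H]1Cc2c(OCc5ccccc5)cc(OCc5ccccc5)cc2O[C@@H]1c1ccc(OCc5ccccc5)c(OCc5ccccc5)c1 | intermediate
10 | 5,7,3',4'-tetra-O-benzyl-3-O-TBS-(−)-epicatechin | CC(C)(C)[Si](C)(C)O[C@@H]1Cc2c(OCc5ccccc5)cc(OCc5ccccc5)cc2O[C@@H]1c1ccc(OCc5ccccc5)c(OCc5ccccc5)c1 | intermediate
11 | 8-bromo-5,7,3',4'-tetra-O-benzyl-3-O-TBS-(−)-epicatechin | CC(C)(C)[Si](C)(C)O[C@@H]1Cc2c(OCc5ccccc5)cc(OCc5ccccc5)c(Br)c2O[C@@H]1c1ccc(OCc5ccccc5)c(OCc5ccccc5)c1 | intermediate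
12 | 8-bromo-6-iodo-5,7,3',4'-tetra-O-benzyl-3-O-TBS-(−)-epicatechin | CC(C)(C)[Si](C)(C)O[C@@H]1Cc2c(OCc5ccccc5)c(I)c(OCc5ccccc5)c(Br)c2O[C@@H]1c1ccc(OCc5ccccc5)c(OCc5ccccc5)c1 | intermediate
13 | 6-(chloromagnesio)-8-bromo-5,7,3',4'-tetra-O-benzyl-3-O-TBS-(−)-epicatechin (arylmagnesium chloride) | CC(C)(C)[Si](C)(C)O[C@@H]1Cc2c(OCc5ccccc5)c([Mg]Cl)c(OCc5ccccc5)c(Br)c2O[C@@H]1c1ccc(OCc5ccccc5)c(OCc5ccccc5)c1 | intermediate
14 | open-chain aryl ether carbinol, (1RS,2R,3R)-propan-1-ol on C6 of the 8-bromo lower flavan | CC(C)(C)[Si](C)(C)O[C@@H]([C@H](Oc1cc(OCc5ccccc5)cc(OCc5ccccc5)c1)c1ccc(OCc5ccccc5)c(OCc5ccccc5)c1)C(O)c2c(OCc5ccccc5)c(Br)c3c(c2OCc5ccccc5)C[C@@H](O[Si](C)(C)C(C)(C)C)[C@@H](c2ccc(OCc5ccccc5)c(OCc5ccccc5)c2)O3 | intermediate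
15 | benzylic (quinone-methide-like) cation at upper C4, formed from carbinol 14 by loss of water | CC(C)(C)[Si](C)(C)O[C@@H]([C@H](Oc1cc(OCc5ccccc5)cc(OCc5ccccc5)c1)c1ccc(OCc5ccccc5)c(OCc5ccccc5)c1)[CH+]c2c(OCc5ccccc5)c(Br)c3c(c2OCc5ccccc5)C[C@@H](O[Si](C)(C)C(C)(C)C)[C@@H](c2ccc(OCc5ccccc5)c(OCc5ccccc5)c2)O3 | intermediate
16 | bis-3-O-TBS perbenzylated 8-bromo epicatechin-(4β→6)-epicatechin (upper unit 2R,3R, 2,3-cis, 3,4-trans) | CC(C)(C)[Si](C)(C)O[C@@H]1[C@@H](c2c(OCc5ccccc5)c(Br)c3c(c2OCc5ccccc5)C[C@@H](O[Si](C)(C)C(C)(C)C)[C@@H](c2ccc(OCc5ccccc5)c(OCc5ccccc5)c2)O3)c2c(OCc5ccccc5)cc(OCc5ccccc5)cc2O[C@@H]1c1ccc(OCc5ccccc5)c(OCc5ccccc5)c1 | intermediate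
17 | perbenzylated 8-bromo epicatechin-(4β→6)-epicatechin, 3,3'-diol | O[C@@H]1[C@@H](c2c(OCc5ccccc5)c(Br)c3c(c2OCc5ccccc5)C[C@@H](O)[C@@H](c2ccc(OCc5ccccc5)c(OCc5ccccc5)c2)O3)c2c(OCc5ccccc5)cc(OCc5ccccc5)cc2O[C@@H]1c1ccc(OCc5ccccc5)c(OCc5ccccc5)c1 | intermediate
18 | 3,4,5-tris(benzyloxy)benzoic acid | OC(=O)c1cc(OCc5ccccc5)c(OCc5ccccc5)c(OCc5ccccc5)c1 | starting material
19 | 3,4,5-tris(benzyloxy)benzoyl chloride | O=C(Cl)c1cc(OCc5ccccc5)c(OCc5ccccc5)c(OCc5ccccc5)c1 | intermediate
20 | perbenzylated 8-bromo procyanidin B-5 3,3'-di-O-gallate | O=C(O[C@@H]1[C@@H](c2c(OCc5ccccc5)c(Br)c3c(c2OCc5ccccc5)C[C@@H](OC(=O)c2cc(OCc5ccccc5)c(OCc5ccccc5)c(OCc5ccccc5)c2)[C@@H](c2ccc(OCc5ccccc5)c(OCc5ccccc5)c2)O3)c2c(OCc5ccccc5)cc(OCc5ccccc5)cc2O[C@@H]1c1ccc(OCc5ccccc5)c(OCc5ccccc5)c1)c1cc(OCc5ccccc5)c(OCc5ccccc5)c(OCc5ccccc5)c1 | intermediate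
21 | procyanidin B-5 3,3'-di-O-gallate | O=C(O[C@@H]1[C@@H](c2c(O)cc3c(c2O)C[C@@H](OC(=O)c2cc(O)c(O)c(O)c2)[C@@H](c2ccc(O)c(O)c2)O3)c2c(O)cc(O)cc2O[C@@H]1c1ccc(O)c(O)c1)c1cc(O)c(O)c(O)c1 | target

**Step count**
Total: 15 steps. Longest linear sequence: 10 steps (steps 1–5, 10, 11, 12, 14, 15, from 1 to 21).

**Steps most likely to fail**

Step 11. The cation may close with poor facial selectivity at C4, lose the C3 proton to a silyl enol ether, or alkylate a second molecule through the free positions of the upper A ring. The fallback makes the interflavan bond intermolecularly with the upper pyran already in place. It sets out from 10: DDQ oxidation in the presence of 2-ethoxyethanol (CH2Cl2, rt) should give 5,7,3',4'-tetra-O-benzyl-3-O-TBS-4β-(2-ethoxyethoxy)-(−)-epicatechin F1. Catalytic TMSOTf (CH2Cl2, −78 °C) then ionises F1 in the presence of an excess of 11, whose C8 bromine leaves C6 as the only nucleophilic carbon, and 3,4-trans capture of the flavan C4 cation should give 16, where the route is rejoined.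

Step 3. Phenoxide opening of the electron-rich glycidic ester may leak through an SN1 path at the benzylic carbon, alkylate the phenol through carbon, or be followed by base-induced loss of phenoxide from the β-aryloxy ester. The fallback removes the ester before the opening and sets out from 3. NaBH4 (MeOH/THF, 0 °C) should give [(2R,3S)-3-[3,4-bis(benzyloxy)phenyl]oxiran-2-yl]methanol F2. The sodium phenoxide of 4 in aqueous NaOH/dioxane (70 °C) opens F2 at the benzylic carbon with inversion, as in known 3-arylglycidol openings, to give (2R,3R)-3-[3,4-bis(benzyloxy)phenyl]-3-[3,5-bis(benzyloxy)phenoxy]propane-1,2-diol F3. TBSOTf/2,6-lutidine gives the 1,2-bis-O-TBS ether of F3, (1R,2R)-1-[3,4-bis(benzyloxy)phenyl]-1-[3,5-bis(benzyloxy)phenoxy]-2,3-bis[(tert-butyldimethylsilyl)oxy]propane F4. HF·pyridine (THF/pyridine, 0 °C) removes the primary silyl group selectively to give (2R,3R)-3-[3,4-bis(benzyloxy)phenyl]-3-[3,5-bis(benzyloxy)phenoxy]-2-[(tert-butyldimethylsilyl)oxy]propan-1-ol F5, and Dess–Martin oxidation returns to the route at 7.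

Step 10. The hindered, basic arylmagnesium may deprotonate the aldehyde at the α-carbon, with epimerisation of the future C3 or loss of the β-aryloxide, instead of adding, or the crowded addition may stall. The fallback is a Nozaki–Hiyama–Kishi coupling, which is non-basic and selective for the iodide. It sets out from 12 and 7: CrCl2 (4 equiv) with catalytic NiCl2 (DMF/THF, rt) should form the transient 6-(dichlorochromio)-8-bromo-5,7,3',4'-tetra-O-benzyl-3-O-TBS-(−)-epicatechin F6, which adds to the aldehyde and returns to the route at 14.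

**Further compounds**
F1 | step 11 | 5,7,3',4'-tetra-O-benzyl-3-O-TBS-4β-(2-ethoxyethoxy)-(−)-epicatechin | CC(C)(C)[Si](C)(C)O[C@@H]1[C@@H](OCCOCC)c2c(OCc5ccccc5)cc(OCc5ccccc5)cc2O[C@@H]1c1ccc(OCc5ccccc5)c(OCc5ccccc5)c1
F2 | step 3 | [(2R,3S)-3-[3,4-bis(benzyloxy)phenyl]oxiran-2-yl]methanol | OC[C@H]1O[C@H]1c1ccc(OCc5ccccc5)c(OCc5ccccc5)c1
F3 | step 3 | (2R,3R)-3-[3,4-bis(benzyloxy)phenyl]-3-[3,5-bis(benzyloxy)phenoxy]propane-1,2-diol | O[C@@H]([C@H](Oc1cc(OCc5ccccc5)cc(OCc5ccccc5)c1)c1ccc(OCc5ccccc5)c(OCc5ccccc5)c1)CO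
F4 | step 3 | (1R,2R)-1-[3,4-bis(benzyloxy)phenyl]-1-[3,5-bis(benzyloxy)phenoxy]-2,3-bis[(tert-butyldimethylsilyl)oxy]propane | CC(C)(C)[Si](C)(C)O[C@@H]([C@H](Oc1cc(OCc5ccccc5)cc(OCc5ccccc5)c1)c1ccc(OCc5ccccc5)c(OCc5ccccc5)c1)CO[Si](C)(C)C(C)(C)C
F5 | step 3 | (2R,3R)-3-[3,4-bis(benzyloxy)phenyl]-3-[3,5-bis(benzyloxy)phenoxy]-2-[(tert-butyldimethylsilyl)oxy]propan-1-ol | CC(C)(C)[Si](C)(C)O[C@@H]([C@H](Oc1cc(OCc5ccccc5)cc(OCc5ccccc5)c1)c1ccc(OCc5ccccc5)c(OCc5ccccc5)c1)CO
F6 | step 10 | 6-(dichlorochromio)-8-bromo-5,7,3',4'-tetra-O-benzyl-3-O-TBS-(−)-epicatechin (transient arylchromium(III)) | CC(C)(C)[Si](C)(C)O[C@@H]1Cc2c(OCc5ccccc5)c([Cr](Cl)Cl)c(OCc5ccccc5)c(Br)c2O[C@@H]1c1ccc(OCc5ccccc5)c(OCc5ccccc5)c1
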